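**Retrosynthetic overview**
1. The target is the 8–5′/7–O–4′ dehydrodimer of two identical chalcone units. Cutting C3–C3a and C2–O1 of the dihydrofuran ring gives two molecules of isoliquiritigenin, so the key step copies the presumed biosynthesis.
2. Enabling feature: C2 carries a para-hydroxyphenyl group, C3 an aroyl group, and C3a is ortho to O1, which is para to the enone chain at C5. Each half is therefore a 4-hydroxystyryl ketone whose phenoxyl radical has spin at the enone α-carbon (becomes C3) and at the ring carbon ortho to oxygen (becomes C3a); the para-oxygen then gives a quinone methide that accepts O1 at C2.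
3. The 2′-OH/C=O pair of each resorcinol ring is a bidentate site. A removable spiroborate of a chiral biaryl diol (a temporary six-membered chelate ring) is placed there to shield one face of the enone α-carbon and to protect the 2′-OH.
4. Ring order: the benzene rings are bought; the chalcone is made by Claisen–Schmidt condensation; the boron chelate rings are put on; the dihydrofuran ring O1–C2–C3–C3a–C7a is closed last in the oxidative dimerisation, and the chelates are hydrolysed in the same work-up.

Key step: step 3

Assumption: the axis of diol 4 cannot be written in SMILES; the enantiomer of the diol is chosen so that the spiroborate chelate (s-cis enone) gives the (2S,3S) product.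

**Step 1**
Reactants: 1 2,4-dihydroxyacetophenone; 2 4-hydroxybenzaldehyde
Product: 3 isoliquiritigenin [(E)-2′,4′,4-trihydroxychalcone]
Conditions: BF3·OEt2 (0.5 equiv), 1,4-dioxane, rt; H2O work-up
Reagents that add atoms: none
Why: Acid-mediated Claisen–Schmidt (crossed aldol) condensation, in which the BF3-activated 2-hydroxyacetophenone enolises and adds to the aldehyde, dehydration gives the thermodynamically favoured E-enone, and chelation of the 2′-OH/C=O pair holds back cyclisation to the flavanone.

**Step 2**
Reactants: 3 isoliquiritigenin; 4 chiral 3,3′-diphenyl-1,1′-bi-2-naphthol of the sense that gives (2S,3S)-9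
Product: 5 3,3′-diphenyl-binaphtholate spiroborate of isoliquiritigenin (boron bound to the 2′-oxygen and the ketone oxygen; 4-OH and 4′-OH free)
Conditions: B(OiPr)3 (1.0 equiv), toluene–THF, 4 Å MS, 60 °C; evaporate with toluene, use crude
Reagents that add atoms: triisopropyl borate, CC(C)OB(OC(C)C)OC(C)C
Why: Borate transesterification with chelation, in which the three isopropoxy groups are exchanged for the two naphtholate oxygens and the 2′-phenolate and the ketone oxygen completes the tetracoordinate spiroborate, the same 2′-hydroxychalcone–binaphthol–boron chelate that serves as the reactive complex in boron-templated chalcone Diels–Alder reactions; removal of isopropanol drives it, and the non-chelating 4- and 4′-OH groups cannot compete with two chelate rings.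

**Step 3**
Reactants: 5 (two molecules)
Product: 9 target CNP0288976.2 [(2S,3S)-trans-2,3-dihydrobenzofuran], via phenoxyl radical 6 (not isolated), via quinone methide 7 (not isolated), via bis-spiroborate dimer 8 (not isolated)
Conditions: Ag2O (1.0 equiv), 4 Å MS, CH2Cl2, 0 °C to rt, dark; filter; then aq. citric acid, THF, rt (diol 4 recovered)
Reagents that add atoms: none
Why: Proposed new method: Ag(I) oxidises the free 4-OH of 5 to phenoxyl radical 6, whose spin reaches C8 (the enone α-carbon) and the ring carbons ortho to oxygen; two radicals couple C8–C5′ as in the presumed biosynthesis (this bond becomes C3–C3a), rearomatisation gives p-quinone methide 7, and its ortho-phenol closes the dihydrofuran ring by 5-exo-trig oxa-1,6-addition to the methide carbon (C2–O1) to give 8. The closest known reactions are the Ag2O- or peroxidase-mediated 8–5′ dehydrodimerisation of 4-hydroxycinnamoyl compounds, including its variant with a chiral auxiliary on the acyl group, and the binaphthol–boron-templated enantioselective Diels–Alder reaction of 2′-hydroxychalcones, where the same chelate differentiates the faces of the same Cα=Cβ bond; new is the use of this chelate to steer a radical–radical coupling. C3 is set in the coupling: the chelate holds the enone s-cis and the 3-phenyl group of the appropriate ligand enantiomer should cover the Re face of C8, so that the partner bonds to the Si face and gives 3S. C2 is set in the ring closure under substrate control: the phenol adds to the methide carbon anti to the bulky chelated aroyl group, giving the 2,3-trans (2S) isomer, which is also the more stable one. The step needs 8–5′ regioselectivity over 8–8′ and 8–O–4′ coupling and chemoselectivity for the styryl phenol: the bulky chelate at C8 disfavours 8–8′ coupling, the locked 2′-oxygen can neither be oxidised nor trap the quinone methide as a flavanone, and the 4′-OH is a para-acylphenol with a stronger O–H bond than the conjugated 4-OH. Mild acidic hydrolysis of the two spiroborates then releases 9 without base, which matters because C3–H is α to a ketone and β to an aryloxy leaving group.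

**Compound list**
1 | 2,4-dihydroxyacetophenone | CC(=O)c1ccc(O)cc1O | starting material
2 | 4-hydroxybenzaldehyde | O=Cc1ccc(O)cc1 | starting material
3 | isoliquiritigenin, (E)-1-(2,4-dihydroxyphenyl)-3-(4-hydroxyphenyl)prop-2-en-1-one | O=C(/C=C/c1ccc(O)cc1)c1ccc(O)cc1O | intermediate
4 | 3,3′-diphenyl-1,1′-bi-2-naphthol (one enantiomer) | Oc1c(-c2ccccc2)cc2ccccc2c1-c1c(O)c(-c2ccccc2)cc2ccccc12 | starting material
5 | spiroborate of 3 and 4: tetracoordinate boron bound to both naphtholate oxygens, the 2′-oxygen and the ketone oxygen of the E-chalcone | [O+]1=C(/C=C/c2ccc(O)cc2)c2ccc(O)cc2O[B-]13Oc4c(-c5ccccc5)cc5ccccc5c4-c4c(O3)c(-c5ccccc5)cc5ccccc45 | intermediate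
6 | phenoxyl radical of 5 (oxygen radical at the former 4-OH) | [O+]1=C(/C=C/c2ccc([O])cc2)c2ccc(O)cc2O[B-]13Oc4c(-c5ccccc5)cc5ccccc5c4-c4c(O3)c(-c5ccccc5)cc5ccccc45 | intermediate
7 | 8–5′-coupled p-quinone methide with free ortho-phenol, both ketones still chelated, new stereocentre (the future C3) R | [O+]1=C(/C=C/c2ccc(O)c(c2)[C@H](C(=[O+]4)c5ccc(O)cc5O[B-]46Oc7c(-c8ccccc8)cc8ccccc8c7-c7c(O6)c(-c8ccccc8)cc8ccccc78)C=C2C=CC(=O)C=C2)c2ccc(O)cc2O[B-]13Oc4c(-c5ccccc5)cc5ccccc5c4-c4c(O3)c(-c5ccccc5)cc5ccccc45 | intermediate
8 | bis-spiroborate of the (2S,3S)-trans-dihydrobenzofuran dimer (both 2-oxyaryl ketones chelated to boron–diol) | [O+]1=C(/C=C/c2ccc3c(c2)[C@H](C(=[O+]4)c5ccc(O)cc5O[B-]46Oc7c(-c8ccccc8)cc8ccccc8c7-c7c(O6)c(-c8ccccc8)cc8ccccc78)[C@@H](c2ccc(O)cc2)O3)c2ccc(O)cc2O[B-]13Oc4c(-c5ccccc5)cc5ccccc5c4-c4c(O3)c(-c5ccccc5)cc5ccccc45 | intermediate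
9 | CNP0288976.2, (E)-3-[(2S,3S)-3-(2,4-dihydroxybenzoyl)-2-(4-hydroxyphenyl)-2,3-dihydrobenzofuran-5-yl]-1-(2,4-dihydroxyphenyl)prop-2-en-1-one | O=C(/C=C/c1ccc2c(c1)[C@H](C(=O)c1ccc(O)cc1O)[C@@H](c1ccc(O)cc1)O2)c1ccc(O)cc1O | target

**Step count and risks**
Total step count: 3. Longest linear sequence: 3 steps (1 → 3 → 5 → 9).

Steps most likely to fail:

1. Step 3 (Proposed new method). The risks are poor enantioface discrimination in a radical–radical coupling with an early transition state, competing 8–8′ and 8–O–4′ coupling, slow oxidation of the electron-poor chelated phenol, and erosion of C3 by tautomerisation of the quinone methide before ring closure. The fallback uses known chemistry and sets out from 3. Untemplated biomimetic dehydrodimerisation of 3 (horseradish peroxidase/H2O2 in acetone–buffer, or Ag2O in acetone–benzene) should give the trans-dihydrobenzofuran as a racemate, that is 9 together with its (2R,3R)-enantiomer F1. Preparative HPLC on a polysaccharide chiral stationary phase separates the two, and the route is rejoined at 9.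

2. Step 2. The risks are ligand scrambling to homoleptic borates, borylation of the non-chelating phenols and hydrolysis during handling, all of which would leave part of the chalcone untemplated. The fallback assembles the chelate in two stages and sets out from 3 and 4. BF3·OEt2 in CH2Cl2 converts 3 into the robust, isolable difluoroboron chelate F2. HMDS with catalytic TMSCl converts 4 into 2,2′-bis(trimethylsilyloxy)-3,3′-diphenyl-1,1′-binaphthyl F3. F2 and F3 with catalytic TMSOTf in CH2Cl2 should exchange both B–F bonds for B–O bonds with loss of volatile fluorotrimethylsilane, and the route is rejoined at 5.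

3. Step 1. The risks are acid-induced cyclisation of the 2′-hydroxychalcone to the flavanone and low conversion caused by the free phenols. The fallback is a protected, base-mediated condensation and sets out from 1 and 2. MOMCl/K2CO3 in acetone etherifies the non-chelated 4-OH of 1 to give 1-[2-hydroxy-4-(methoxymethoxy)phenyl]ethanone F4, and MOMCl/iPr2NEt converts 2 into 4-(methoxymethoxy)benzaldehyde F5. KOH in EtOH condenses F4 with F5 to (E)-2′-hydroxy-4,4′-bis(methoxymethoxy)chalcone F6, and HCl in MeOH removes both MOM groups, rejoining the route at 3.

**Further compounds**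
F1 | step 3 | (2R,3R)-enantiomer of 9 | O=C(/C=C/c1ccc2c(c1)[C@@H](C(=O)c1ccc(O)cc1O)[C@H](c1ccc(O)cc1)O2)c1ccc(O)cc1O
F2 | step 2 | difluoroboron chelate of isoliquiritigenin (BF2 bound to the 2′-oxygen and the ketone oxygen) | [O+]1=C(/C=C/c2ccc(O)cc2)c2ccc(O)cc2O[B-]1(F)F
F3 | step 2 | 2,2′-bis(trimethylsilyloxy)-3,3′-diphenyl-1,1′-binaphthyl | C[Si](C)(C)Oc1c(-c2ccccc2)cc2ccccc2c1-c1c(O[Si](C)(C)C)c(-c2ccccc2)cc2ccccc12
F4 | step 1 | 1-[2-hydroxy-4-(methoxymethoxy)phenyl]ethanone | CC(=O)c1ccc(OCOC)cc1O
F5 | step 1 | 4-(methoxymethoxy)benzaldehyde | COCOc1ccc(C=O)cc1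
F6 | step 1 | (E)-1-[2-hydroxy-4-(methoxymethoxy)phenyl]-3-[4-(methoxymethoxy)phenyl]prop-2-en-1-one | O=C(/C=C/c1ccc(OCOC)cc1)c1ccc(OCOC)cc1O
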